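**Retrosynthetic overview**

1. The last step closes the ten-membered ring at C6–C7, the bond made when a farnesyl chain closes to the germacrane ring: the C7 end of a C7=C11–C13 allyl unit attacks the C6 aldehyde of a 5-oxo-6-al and the double bond moves to C11=C13.
2. The γ-lactone is closed earlier by 8-OH attacking the C12 ester of a Morita–Baylis–Hillman adduct (the hydroxy-acid closure of 8,12-olides), so the 6-alkoxide formed in the ring closure cannot compete for C12. Of the two angelates, the allylic ring one is the leaving group and the other is the C9 ester of the target.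
3. C7–C10 come from dimethyl 2,3-O-isopropylidene-D-tartrate (C8, C9), C10 from chelation-controlled MeMgBr addition, C1–C6 (C4) from (S)-β-citronellene, C11–C13 from methyl acrylate.
4. Ring order: γ-lactone (step 7), then carbocycle (step 11); no protecting group is used apart from the acetonide already present in the starting material.

Assumption: germacrane numbering as an 8α,12-olide is used (C4 = CHCH3, C5 = ketone, C6 = CHOH, C7 = CH bearing C11, C8 = lactone CH–O, C9 = CH–O-angelate, C10 = C(OH)CH3); the target is then (4S,6S,7S,8R,9S,10R).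

**Route**

Step 1
Reactants: 1 dimethyl (4S,5S)-2,2-dimethyl-1,3-dioxolane-4,5-dicarboxylate
Product: 2 (4S,5S)-N4,N5-dimethoxy-N4,N5,2,2-tetramethyl-1,3-dioxolane-4,5-dicarboxamide
Conditions: MeNHOMe·HCl (3 equiv), iPrMgCl (6 equiv), THF, −20 → 0 °C
Reagents that add atoms: N,O-dimethylhydroxylamine hydrochloride CNOC.Cl
Why: Weinreb amidation of both ester groups by the magnesium amide made in the flask; the stereocentres are not touched and the trans-dioxolane is also the thermodynamic isomer.

Step 2
Reactants: 3 (3S)-3,7-dimethylocta-1,6-diene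
Product: 5 (4S)-4-methylhex-5-en-1-ol, via (4S)-4-methylhex-5-enal 4 (not isolated)
Conditions: O3 (1.0 equiv), CH2Cl2/MeOH 4:1, −78 °C; then NaBH4, −78 → 20 °C
Reagents that add atoms: ozone [O-][O+]=O
Why: Chemoselective ozonolysis of the electron-rich trisubstituted olefin (much faster than the terminal vinyl) with reductive work-up; the stereocentre (later C4) is remote and untouched.

Step 3
Reactants: 5 (4S)-4-methylhex-5-en-1-ol
Product: 6 (3S)-6-bromo-3-methylhex-1-ene
Conditions: CBr4, PPh3, CH2Cl2, 0 °C
Reagents that add atoms: carbon tetrabromide BrC(Br)(Br)Br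
Why: Appel bromination of a primary alcohol under neutral conditions that leave the olefin and the stereocentre alone.

Step 4
Reactants: 6 (3S)-6-bromo-3-methylhex-1-ene; 2 (4S,5S)-N4,N5-dimethoxy-N4,N5,2,2-tetramethyl-1,3-dioxolane-4,5-dicarboxamide
Product: 8 (4S,5S)-N-methoxy-N,2,2-trimethyl-5-[(5S)-5-methylhept-6-enoyl]-1,3-dioxolane-4-carboxamide, via [(4S)-4-methylhex-5-en-1-yl]magnesium bromide 7 (not isolated)
Conditions: Mg, THF, 40 °C; then 2 (1.2 equiv), THF, −78 → −20 °C; aq. NH4Cl
Reagents that add atoms: none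
Why: Grignard mono-addition to a Weinreb amide, whose chelated tetrahedral intermediate blocks over-addition; the two amide groups of C2-symmetric 2 are equivalent, so either gives the same ketone (C10=O, C1–C6 chain attached).

Step 5
Reactants: 8 (4S,5S)-N-methoxy-N,2,2-trimethyl-5-[(5S)-5-methylhept-6-enoyl]-1,3-dioxolane-4-carboxamide
Product: 10 (4S,5S)-5-[(2R,6S)-2-hydroxy-6-methyloct-7-en-2-yl]-2,2-dimethyl-1,3-dioxolane-4-carbaldehyde, via bromomagnesium tertiary alkoxide 9 (not isolated)
Conditions: MeMgBr (1.2 equiv), Et2O/CH2Cl2, −78 °C; then iBu2AlH (3 equiv), −78 °C; aq. KNaC4H4O6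
Reagents that add atoms: methylmagnesium bromide C[Mg]Br
Why: Cram-chelate-controlled Grignard addition (Mg bridges the ketone oxygen and the α-dioxolane oxygen, methyl enters from the face of the α-hydrogen) sets 10R, and the remaining Weinreb amide is then reduced in the same flask to the C7 aldehyde through its stable aluminium hemiaminal.

Step 6
Reactants: 10 (4S,5S)-5-[(2R,6S)-2-hydroxy-6-methyloct-7-en-2-yl]-2,2-dimethyl-1,3-dioxolane-4-carbaldehyde
Product: 12 methyl 2-{hydroxy[(4R,5S)-5-[(2R,6S)-2-hydroxy-6-methyloct-7-en-2-yl]-2,2-dimethyl-1,3-dioxolan-4-yl]methyl}prop-2-enoate (both carbinol epimers)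
Conditions: methyl acrylate (5 equiv), DABCO (1 equiv), 1,4-dioxane/H2O 1:1, 20 °C, 48 h
Reagents that add atoms: methyl acrylate C=CC(=O)OC
Why: Morita–Baylis–Hillman reaction of an activated α-alkoxy aldehyde joins the acrylate α-carbon (C11) to C7; the new carbinol centre forms as a mixture, which does not matter because C7 later becomes an allyl terminus.

Step 7
Reactants: 12 Morita–Baylis–Hillman adduct
Product: 13 (5R)-5-[(1S,2R,6S)-1,2-dihydroxy-2,6-dimethyloct-7-en-1-yl]-4-hydroxy-3-methylideneoxolan-2-one (both C4 epimers)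
Conditions: CF3CO2H/H2O 9:1, 0 °C, 1 h
Reagents that add atoms: none
Why: Acid hydrolysis of the acetonide, then spontaneous lactonisation of the freed 8-OH onto the acrylate ester (γ-lactone favoured over the δ-lactone from 9-OH); no stereocentre is touched and the tertiary 10-OH is protected from ionisation by the adjacent oxygenated carbon.

Step 8
Reactants: 13 lactone triol
Product: 14 bis-angelate of 13 (ring C4–O and side-chain C1′–O esterified as (2Z)-2-methylbut-2-enoates; tertiary OH free)
Conditions: angelic acid (5 equiv), 2,4,6-trichlorobenzoyl chloride (5 equiv), Et3N (10 equiv), toluene, 20 °C, 2 h; then 13, 75 °C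
Reagents that add atoms: angelic acid C/C=C(/C)C(=O)O
Why: Yamaguchi-type esterification with the preformed mixed anhydride and no nucleophilic catalyst, conditions under which angelates do not isomerise to tiglates; both secondary hydroxyls react and the tertiary 10-OH does not.

Step 9
Reactants: 14 bis-angelate
Product: 15 bis-angelate 7′,8′-diol (vinyl converted to CH(OH)CH2OH; both carbinol epimers)
Conditions: OsO4 (2 mol %), N-methylmorpholine N-oxide (1.3 equiv), acetone/H2O 5:1, 0 °C; aq. Na2SO3
Reagents that add atoms: osmium tetroxide O=[Os](=O)(=O)=O; N-methylmorpholine N-oxide C[N+]1([O-])CCOCC1; water O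
Why: Upjohn dihydroxylation, in which electrophilic OsO4 selects the only unconjugated olefin (the other three are electron-poor acrylate-type olefins); the new carbinol centre is oxidised away in the next step.

Step 10
Reactants: 15 bis-angelate diol
Product: 16 bis-angelate 2-oxoaldehyde (side chain ends in C4H(CH3)–C5(=O)–C6H=O)
Conditions: Dess–Martin periodinane (3 equiv), CH2Cl2, 0 → 20 °C; crude product used at once
Reagents that add atoms: none
Why: Dess–Martin oxidation of both hydroxyls of the 1,2-diol gives the 2-oxoaldehyde without C–C cleavage; the near-neutral conditions keep the enolisable C4 stereocentre intact.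

Step 11
Reactants: 16 bis-angelate 2-oxoaldehyde
Product: 18 target germacranolide CNP0311008.1, via allylindium iodide angelate 17 (not isolated)
Conditions: Pd(PPh3)4 (10 mol %), InI (2.5 equiv), THF, 2 mM (16 added over 10 h), 20 °C; aq. NH4Cl
Reagents that add atoms: none
Why: Proposed new method: zerovalent palladium ionises only the allylic ring angelate to a π-allyl complex, which monovalent indium (InI) reduces to the nucleophilic allylindium 17 (indium on C13); its γ-carbon C7 then adds to the aldehyde carbon C6 (far more electrophilic than the C5 ketone) through a six-membered chair transition state, anti to the C8 side chain (trans-lactone, 7S) and with the acyl group equatorial (6S), regenerating the exocyclic C11=C13 methylene; the closest known reactions are the palladium-catalysed InI-mediated umpolung allylation of aldehydes by allylic esters and the macrocyclic Barbier/Nozaki–Hiyama–Kishi closure of germacranolides from 2-(bromomethyl)acrylates.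

**Compound list**

1 | dimethyl (4S,5S)-2,2-dimethyl-1,3-dioxolane-4,5-dicarboxylate (dimethyl 2,3-O-isopropylidene-D-tartrate) | COC(=O)[C@H]1OC(C)(C)O[C@@H]1C(=O)OC | starting material
2 | (4S,5S)-N4,N5-dimethoxy-N4,N5,2,2-tetramethyl-1,3-dioxolane-4,5-dicarboxamide | CON(C)C(=O)[C@H]1OC(C)(C)O[C@@H]1C(=O)N(C)OC | intermediate
3 | (3S)-3,7-dimethylocta-1,6-diene ((S)-β-citronellene) | CC(C)=CCC[C@H](C)C=C | starting material
4 | (4S)-4-methylhex-5-enal (not isolated) | O=CCC[C@H](C)C=C | intermediate
5 | (4S)-4-methylhex-5-en-1-ol | OCCC[C@H](C)C=C | intermediate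
6 | (3S)-6-bromo-3-methylhex-1-ene | BrCCC[C@H](C)C=C | intermediate
7 | [(4S)-4-methylhex-5-en-1-yl]magnesium bromide (not isolated) | Br[Mg]CCC[C@H](C)C=C | intermediate
8 | (4S,5S)-N-methoxy-N,2,2-trimethyl-5-[(5S)-5-methylhept-6-enoyl]-1,3-dioxolane-4-carboxamide | CON(C)C(=O)[C@H]1OC(C)(C)O[C@@H]1C(=O)CCC[C@H](C)C=C | intermediate
9 | bromomagnesium alkoxide of (4S,5S)-5-[(2R,6S)-2-hydroxy-6-methyloct-7-en-2-yl]-N-methoxy-N,2,2-trimethyl-1,3-dioxolane-4-carboxamide (not isolated) | CON(C)C(=O)[C@H]1OC(C)(C)O[C@@H]1[C@](C)(O[Mg]Br)CCC[C@H](C)C=C | intermediate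
10 | (4S,5S)-5-[(2R,6S)-2-hydroxy-6-methyloct-7-en-2-yl]-2,2-dimethyl-1,3-dioxolane-4-carbaldehyde | O=C[C@H]1OC(C)(C)O[C@@H]1[C@](C)(O)CCC[C@H](C)C=C | intermediate
11 | — (number not used; methyl acrylate is listed as a reagent in step 6) | — | —
12 | methyl 2-{hydroxy[(4R,5S)-5-[(2R,6S)-2-hydroxy-6-methyloct-7-en-2-yl]-2,2-dimethyl-1,3-dioxolan-4-yl]methyl}prop-2-enoate (carbinol epimers) | COC(=O)C(=C)C(O)[C@H]1OC(C)(C)O[C@@H]1[C@](C)(O)CCC[C@H](C)C=C | intermediate
13 | (5R)-5-[(1S,2R,6S)-1,2-dihydroxy-2,6-dimethyloct-7-en-1-yl]-4-hydroxy-3-methylideneoxolan-2-one (C4 epimers) | C=C1C(=O)O[C@@H]([C@H](O)[C@](C)(O)CCC[C@H](C)C=C)C1O | intermediate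
14 | bis-angelate of 13 (ring 4-O and side-chain 1′-O (2Z)-2-methylbut-2-enoates, tertiary OH free) | C=C1C(=O)O[C@@H]([C@H](OC(=O)/C(C)=C\C)[C@](C)(O)CCC[C@H](C)C=C)C1OC(=O)/C(C)=C\C | intermediate
15 | bis-angelate 7′,8′-diol (vinyl of 14 dihydroxylated; carbinol epimers) | C=C1C(=O)O[C@@H]([C@H](OC(=O)/C(C)=C\C)[C@](C)(O)CCC[C@H](C)C(O)CO)C1OC(=O)/C(C)=C\C | intermediate
16 | bis-angelate 2-oxoaldehyde (side chain ends in CH(CH3)–C(=O)–CHO) | C=C1C(=O)O[C@@H]([C@H](OC(=O)/C(C)=C\C)[C@](C)(O)CCC[C@H](C)C(=O)C=O)C1OC(=O)/C(C)=C\C | intermediate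
17 | allylindium iodide angelate: butenolide carrying CH2–In(I)(O-angelate) on C11, 9-O-angelate and the 2-oxoaldehyde chain (not isolated) | O=C1O[C@@H]([C@H](OC(=O)/C(C)=C\C)[C@](C)(O)CCC[C@H](C)C(=O)C=O)C=C1C[In](I)OC(=O)/C(C)=C\C | intermediate
18 | CNP0311008.1, (4S,6S,7S,8R,9S,10R)-9-angeloyloxy-6,10-dihydroxy-5-oxogermacr-11(13)-en-8,12-olide | C=C1C(=O)O[C@@H]2[C@@H]1[C@H](O)C(=O)[C@@H](C)CCC[C@@](C)(O)[C@H]2OC(=O)/C(C)=C\C | target

**Step count and risks**

Total step count: 11. Longest linear sequence: 10 steps (3 → 18 through steps 2–11); the tartrate branch is 9 steps (1 → 18 through steps 1 and 4–11).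

Three steps most likely to fail:

Step 11 (umpolung macro-allylation onto the 2-oxoaldehyde). Risks are reduction or hydration of the 2-oxoaldehyde, oligomerisation, and the wrong C6/C7 diastereomer. The fallback sets out from 15 and comes back at 18. The allylic ring angelate of 15 is exchanged for bromide with allylic transposition (MgBr2·OEt2, CH2Cl2, 0 °C) to give the 3-(bromomethyl)butenolide diol F1. Dess–Martin oxidation as in step 10 gives the bromo 2-oxoaldehyde F2. The ring is then closed without palladium by direct metal insertion (In powder, THF/H2O, 2 mM, 20 °C), a stoichiometric Barbier macro-allylation that tolerates the hydrated glyoxal, giving 18.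

Step 9 (dihydroxylation of the vinyl group beside three conjugated olefins). The fallback sets out from 14 and comes back at 15. Dimethyldioxirane (acetone, 0 °C), which does not attack acrylate-type olefins, epoxidises the vinyl group to the terminal epoxide F3. Acid-catalysed hydrolysis (cat. HClO4, THF/H2O, 0 °C) opens it to the diol 15.

Step 8 (double angeloylation, one site hindered, with risk of Z→E isomerisation). The fallback sets out from 13 and comes back at 14. Angelic anhydride with pyridine (CH2Cl2, 0 °C) acylates only the unhindered ring hydroxyl to give the ring mono-angelate F4. The hindered side-chain hydroxyl is esterified with 2-[bis(2,2,2-trifluoroethoxy)phosphoryl]propanoyl chloride (pyridine, CH2Cl2, 20 °C) to give the phosphonopropionate F5. A Still–Gennari olefination with acetaldehyde (KN(SiMe3)2, 18-crown-6, THF, −78 °C) then builds the Z-enoate in place and gives 14.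

Further compounds
F1 | step 11 | 3-(bromomethyl)butenolide with 9-O-angelate, free tertiary OH and terminal 1,2-diol | O=C1O[C@@H]([C@H](OC(=O)/C(C)=C\C)[C@](C)(O)CCC[C@H](C)C(O)CO)C=C1CBr
F2 | step 11 | 3-(bromomethyl)butenolide with 9-O-angelate, free tertiary OH and terminal 2-oxoaldehyde | O=C1O[C@@H]([C@H](OC(=O)/C(C)=C\C)[C@](C)(O)CCC[C@H](C)C(=O)C=O)C=C1CBr
F3 | step 9 | terminal epoxide of bis-angelate 14 | C=C1C(=O)O[C@@H]([C@H](OC(=O)/C(C)=C\C)[C@](C)(O)CCC[C@H](C)C2CO2)C1OC(=O)/C(C)=C\C
F4 | step 8 | ring mono-angelate of 13 (side-chain secondary OH free) | C=C1C(=O)O[C@@H]([C@H](O)[C@](C)(O)CCC[C@H](C)C=C)C1OC(=O)/C(C)=C\C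
F5 | step 8 | ring angelate, side-chain 2-[bis(2,2,2-trifluoroethoxy)phosphoryl]propanoate | C=C1C(=O)O[C@@H]([C@H](OC(=O)C(C)P(=O)(OCC(F)(F)F)OCC(F)(F)F)[C@](C)(O)CCC[C@H](C)C=C)C1OC(=O)/C(C)=C\C
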